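**Assumption:** the target has no stereocentres, so "single enantiomer" has no consequence here. It is isolated as an ammonium or alkali salt of the sulfate monoester and drawn as the free acid.

## Retrosynthetic overview
- Disconnect the 7-O-sulfate last: sulfate the one free 7-OH of a tetra-O-benzyl flavone, then remove all benzyl groups by hydrogenolysis.
- The flavone C-ring comes from I2/DMSO oxidative cyclisation of a 2'-hydroxychalcone. The ring oxygen is fixed because only one phenol ortho to the ketone is free.
- The chalcone comes from Claisen–Schmidt condensation of an A-ring acetophenone with a 3,4-bis(benzyloxy)benzaldehyde made from catechol.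
- Key radical step: photochemical radical acylation of 2,6-bis(MOM-oxy)-1,4-benzoquinone with acetaldehyde forms the C4a–C4 bond and sets the 1,2,3,5-tetraoxygenated A ring (O at C5, C7, C8, C8a) in one operation. The quinone is made from resorcinol by directed ortho-metalation and Fremy oxidation.
- Order of ring formation: A ring (quinone to arene), then B ring by aldol, then C ring by cyclisation.

## Route

**Step 1**
Reactants: 1, resorcinol
Product: 2, 1,3-bis(methoxymethoxy)benzene
Conditions: MOMCl (2.5 equiv), iPr2NEt, CH2Cl2, 0 °C to rt
Reagents that add atoms: MOMCl, COCCl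
Why: Double MOM protection of the phenols (Williamson-type etherification) gives a strong bidentate directing group for the next step; no stereocentres.

**Step 2**
Reactants: 2
Product: 3, 2,6-bis(methoxymethoxy)phenol
Conditions: n-BuLi, THF, 0 °C; then B(OMe)3, –78 °C to rt; then 30% H2O2, NaOH, 0 °C
Reagents that add atoms: B(OMe)3, COB(OC)OC (boron carrier); H2O2, OO (source of the phenol O)
Why: Directed ortho-metalation occurs selectively at C2, between the two MOM-oxy groups, and borylation–oxidation converts C–Li to C–OH. This installs the future C8 oxygen.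

**Step 3**
Reactants: 3
Product: 4, 2,6-bis(methoxymethoxy)-1,4-benzoquinone
Conditions: Fremy's salt (2.2 equiv), KH2PO4 buffer, acetone/H2O, rt
Reagents that add atoms: Fremy's salt, [K+].[K+].[O]N(S(=O)(=O)[O-])S(=O)(=O)[O-] (O delivered by nitroxide/water)
Why: Teuber oxidation proceeds through a phenoxyl radical trapped by the persistent nitroxide radical para to the OH. This installs the future C5 oxygen and gives a symmetric quinone whose two CH positions are equivalent, so acylation has no regiochemical ambiguity.

**Step 4**
Reactants: 5, catechol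
Product: 6, 1,2-bis(benzyloxy)benzene
Conditions: BnBr (2.3 equiv), K2CO3, DMF, 60 °C
Reagents that add atoms: BnBr, BrCc1ccccc1
Why: Williamson bis-benzylation protects the B-ring catechol as groups removable in the final hydrogenolysis.

**Step 5**
Reactants: 6
Product: 7, 3,4-bis(benzyloxy)benzaldehyde
Conditions: Cl2CHOMe, TiCl4, CH2Cl2, 0 °C
Reagents that add atoms: Cl2CHOMe, ClC(Cl)OC
Why: Rieche formylation goes para to one OBn, the least hindered activated position, giving the single 3,4-disubstituted aldehyde.

**Step 6 (key radical step)**
Reactants: 4; 8, acetaldehyde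
Product: 9, 1-[2,5-dihydroxy-4,6-bis(methoxymethoxy)phenyl]ethan-1-one
Conditions: 8 (30 equiv), MeCN, blue LEDs (450 nm), N2, 25 °C, sealed
Reagents that add atoms: none besides 8 (CC=O)
Why: Photoacylation of a quinone with an aldehyde: triplet quinone abstracts the aldehydic H, and the acetyl radical couples at the quinone CH flanked by C=O and C–OMOM. Tautomerisation gives the acylhydroquinone. This redox-neutral C–C bond formation sets the A-ring pattern, with the acetyl flanked by two oxygens and one of them ortho to a further oxygen; no stereocentre is formed.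

**Step 7**
Reactants: 9
Product: 10, 1-[2,5-bis(benzyloxy)-4,6-bis(methoxymethoxy)phenyl]ethan-1-one
Conditions: BnBr (3 equiv), K2CO3, TBAI (cat.), DMF, 60 °C, N2
Reagents that add atoms: BnBr, BrCc1ccccc1
Why: Dibenzylation of the air-sensitive hydroquinone caps the future C8-O and C5-O. Blocking the C5 oxygen ensures that later ring closure can only occur through the O that will become O1.

**Step 8**
Reactants: 10; 7
Product: 11, (E)-1-[2,5-bis(benzyloxy)-4,6-bis(methoxymethoxy)phenyl]-3-[3,4-bis(benzyloxy)phenyl]prop-2-en-1-one
Conditions: KOH (aq), EtOH/THF, 50 °C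
Reagents that add atoms: none
Why: Claisen–Schmidt condensation with a non-enolisable aldehyde; the E-alkene is the thermodynamic product, and MOM and Bn ethers are base-stable.

**Step 9**
Reactants: 11
Product: 12, (E)-1-[2,5-bis(benzyloxy)-4,6-dihydroxyphenyl]-3-[3,4-bis(benzyloxy)phenyl]prop-2-en-1-one
Conditions: 6 M HCl, THF/MeOH, 50 °C
Reagents that add atoms: none
Why: Acidolysis of the aryl MOM acetals frees the ortho phenol that becomes O1 and the para phenol that becomes C7-OH, while benzyl ethers survive. Partial oxa-Michael closure to the flavanone is harmless because the next step oxidises both.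

**Step 10**
Reactants: 12
Product: 13, 5,8-bis(benzyloxy)-2-[3,4-bis(benzyloxy)phenyl]-7-hydroxy-4H-chromen-4-one
Conditions: I2 (0.2 equiv), DMSO, 110 °C
Reagents that add atoms: none
Why: I2/DMSO oxidative cyclisation of a 2'-hydroxychalcone (conjugate addition, then iodination and elimination, with DMSO reoxidising iodide). Only one ortho phenol is free, so the 5,7,8-oxygenation pattern is obtained and the 5,6,7 isomer is excluded.

**Step 11**
Reactants: 13
Product: 14, 7-O-sulfate (trimethylammonium salt) of 13
Conditions: Me3N·SO3 (3 equiv), Et3N, MeCN, 60 °C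
Reagents that add atoms: Me3N·SO3, C[N+](C)(C)S(=O)(=O)[O-]
Why: O-Sulfation of the sole free (and acidic) phenol; all other oxygens are benzylated, so the reaction is chemoselective.

**Step 12**
Reactants: 14
Product: 15, 8-hydroxyluteolin 7-sulfate (target)
Conditions: H2 (1 atm), 10% Pd/C, THF/MeOH, rt, degassed; then ion exchange
Reagents that add atoms: none
Why: Hydrogenolysis removes all four benzyl groups (releasing toluene) and leaves the aryl sulfate monoester and the flavone C2=C3 bond intact.

## Compound list
1 | resorcinol | Oc1cccc(O)c1 | starting material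
2 | 1,3-bis(methoxymethoxy)benzene | COCOc1cccc(OCOC)c1 | intermediate
3 | 2,6-bis(methoxymethoxy)phenol | COCOc1cccc(OCOC)c1O | intermediate
4 | 2,6-bis(methoxymethoxy)-1,4-benzoquinone | COCOC1=CC(=O)C=C(OCOC)C1=O | intermediate
5 | catechol | Oc1ccccc1O | starting material
6 | 1,2-bis(benzyloxy)benzene | c1ccc(OCc2ccccc2)c(OCc2ccccc2)c1 | intermediate
7 | 3,4-bis(benzyloxy)benzaldehyde | O=Cc1ccc(OCc2ccccc2)c(OCc2ccccc2)c1 | intermediate
8 | acetaldehyde | CC=O | starting material
9 | 1-[2,5-dihydroxy-4,6-bis(methoxymethoxy)phenyl]ethanone | CC(=O)c1c(O)cc(OCOC)c(O)c1OCOC | intermediate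
10 | 1-[2,5-bis(benzyloxy)-4,6-bis(methoxymethoxy)phenyl]ethanone | CC(=O)c1c(OCc2ccccc2)cc(OCOC)c(OCc2ccccc2)c1OCOC | intermediate
11 | tetra-O-benzyl bis-MOM chalcone | O=C(/C=C/c1ccc(OCc2ccccc2)c(OCc2ccccc2)c1)c1c(OCc2ccccc2)cc(OCOC)c(OCc2ccccc2)c1OCOC | intermediate
12 | 2',4'-dihydroxy-3',6',3,4-tetrabenzyloxychalcone | O=C(/C=C/c1ccc(OCc2ccccc2)c(OCc2ccccc2)c1)c1c(OCc2ccccc2)cc(O)c(OCc2ccccc2)c1O | intermediate
13 | 5,8,3',4'-tetra-O-benzyl-7-hydroxyflavone | O=c1cc(-c2ccc(OCc3ccccc3)c(OCc3ccccc3)c2)oc2c(OCc3ccccc3)c(O)cc(OCc3ccccc3)c12 | intermediate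
14 | 7-sulfate of 13, Me3NH+ salt | O=c1cc(-c2ccc(OCc3ccccc3)c(OCc3ccccc3)c2)oc2c(OCc3ccccc3)c(OS(=O)(=O)[O-])cc(OCc3ccccc3)c12.C[NH+](C)C | intermediate
15 | 8-hydroxyluteolin 7-sulfate | O=c1cc(-c2ccc(O)c(O)c2)oc2c(O)c(OS(=O)(=O)O)cc(O)c12 | target

## Totals
Total steps: 12. Longest linear sequence: 10 (steps 1, 2, 3, 6, 7, 8, 9, 10, 11, 12; the catechol branch of steps 4–5 joins at step 8).

## Three steps most likely to fail
1. **Step 6, radical acylation.** Risks are over-acylation, competing H-abstraction from the MOM groups, and low conversion. Fallback: change to a polar route. Reduce 4 with Na2S2O4 and dibenzylate, then ortho-lithiate at C3 (directed by the adjacent OMOM) and quench with N-methoxy-N-methylacetamide to give 10 directly.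
2. **Step 10, I2/DMSO cyclisation.** Ring iodination, HI-induced debenzylation, or a sluggish hindered substrate could interfere. Fallback: change to a halogen-free two-stage closure. Cyclise 12 to the flavanone with NaOAc/EtOH, then dehydrogenate with DDQ.
3. **Step 12, final hydrogenolysis.** The product contains an air-sensitive 5,8-hydroquinone, and the sulfate or C2=C3 bond might not survive. Fallback: change the order of events. Hydrogenolyse 13 to 8-hydroxyluteolin, then sulfate regioselectively at 7-OH with an arylsulfotransferase using p-nitrophenyl sulfate as donor.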